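**Retrosynthetic overview**
- Last disconnection: the four O–benzyl bonds (two on the central ring, two on the outer phenols) are cut together by hydrogenolysis, so the free ortho-hydroxy aryl esters appear only at the very end.
- The two different aryl ester C(=O)–O bonds are cut one after the other back to a centrosymmetric tetra-O-benzyl hydroquinone. Its two free OH groups are equivalent, so the first acylation can give only one monoester; the (S)-3-acetoxybutanoyl group goes on last.
- Hydroquinone ⇒ quinone (reduction). The two aryl–aryl bonds ⇒ double Suzuki–Miyaura coupling of 2,5-bis(benzyloxy)-3,6-dibromo-1,4-benzoquinone ⇒ bromanil + benzyloxide.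
- The only stereocentre is bought as (S)-3-hydroxybutanoic acid and is only O-acetylated.
- No ring is formed: the central ring is that of bromanil, and the two outer rings arrive ready-made in the boronic acid, both attached in one step.

Assumption: the single stereocentre is (S), as read from the SMILES, and bromanil, sodium benzyloxide solution, the boronic acid, the acid chloride and (S)-3-hydroxybutanoic acid are bought.

**Step 1**
Reactants: 1 tetrabromo-1,4-benzoquinone (bromanil)
Product: 3 2,5-bis(benzyloxy)-3,6-dibromo-1,4-benzoquinone, via tribromo(benzyloxy)quinone 2 (not isolated)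
Conditions: NaOCH2Ph (2.1 equiv, 1 M in benzyl alcohol), THF, −20 °C → 0 °C
Reagents that add atoms: sodium benzyloxide, [Na+].[O-]Cc1ccccc1
Why: Nucleophilic vinylic substitution (addition–elimination) on the tetrahaloquinone, in which the first benzyloxy group turns the carbonyl it is conjugated to into a vinylogous ester, so the second alkoxide adds to the other, still activated enone unit and gives the 2,5-pattern, after which the doubly deactivated product does not react further.

**Step 2**
Reactants: 3 2,5-bis(benzyloxy)-3,6-dibromo-1,4-benzoquinone; 4 [4-(benzyloxy)phenyl]boronic acid (2.5 equiv)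
Product: 6 2,5-bis(benzyloxy)-3,6-bis[4-(benzyloxy)phenyl]-1,4-benzoquinone, via monoarylated bromoquinone 5 (not isolated)
Conditions: PdCl2(dppf) (5 mol %), K2CO3, degassed 1,4-dioxane, 90 °C, Ar
Reagents that add atoms: none
Why: Double Suzuki–Miyaura coupling, in which the C–Br bonds of the electron-poor bromoquinone add readily to zerovalent palladium formed from PdCl2(dppf), the unhindered boronic acid transmetalates easily, and the benzyl ethers tolerate carbonate in dioxane.

**Step 3**
Reactants: 6 2,5-bis(benzyloxy)-3,6-bis[4-(benzyloxy)phenyl]-1,4-benzoquinone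
Product: 7 2,5-bis(benzyloxy)-3,6-bis[4-(benzyloxy)phenyl]benzene-1,4-diol
Conditions: Na2S2O4, THF/H2O, rt, Ar; used at once
Reagents that add atoms: none
Why: Quinone-to-hydroquinone reduction by dithionite, a two-electron, two-proton reduction that touches neither the benzyl ethers nor the aryl–aryl bonds.

**Step 4**
Reactants: 7 2,5-bis(benzyloxy)-3,6-bis[4-(benzyloxy)phenyl]benzene-1,4-diol; 8 3-phenylpropanoyl chloride (0.95 equiv)
Product: 9 2,5-bis(benzyloxy)-3,6-bis[4-(benzyloxy)phenyl]-4-hydroxyphenyl 3-phenylpropanoate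
Conditions: pyridine, DMAP (cat.), CH2Cl2, −20 °C → 0 °C, Ar; recovered 7 recycled
Reagents that add atoms: none
Why: DMAP-catalysed O-acylation (nucleophilic acyl substitution) of a diol whose two hydroxyl groups are related by the inversion centre of the ring, so either one gives the same monoester, while a slight deficit of acid chloride and the weaker donor effect of the new para-acyloxy group hold back the second acylation.

**Step 5**
Reactants: 10 (S)-3-hydroxybutanoic acid
Product: 11 (S)-3-acetoxybutanoic acid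
Conditions: AcCl (3 equiv), neat, 0 °C → rt, then evaporation
Reagents that add atoms: acetyl chloride, CC(=O)Cl
Why: O-Acetylation of the secondary alcohol by acetyl chloride (nucleophilic acyl substitution), which does not break the C–O bond at the stereocentre, so the (S) configuration of the bought acid is kept.

**Step 6**
Reactants: 9 2,5-bis(benzyloxy)-3,6-bis[4-(benzyloxy)phenyl]-4-hydroxyphenyl 3-phenylpropanoate; 11 (S)-3-acetoxybutanoic acid (1.5 equiv)
Product: 13 2,5-bis(benzyloxy)-3,6-bis[4-(benzyloxy)phenyl]-4-[(3-phenylpropanoyl)oxy]phenyl (3S)-3-acetoxybutanoate, via O-acylisourea 12 (not isolated)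
Conditions: DCC (1.5 equiv), DMAP (0.1 equiv), CH2Cl2, 0 °C → rt
Reagents that add atoms: none
Why: Steglich esterification, in which DCC activates the acid and DMAP carries the acyl group to the hindered phenol at low temperature, no bond to the stereocentre is touched, and the mild conditions keep beta-elimination of acetate to the crotonate in check.

**Step 7**
Reactants: 13 2,5-bis(benzyloxy)-3,6-bis[4-(benzyloxy)phenyl]-4-[(3-phenylpropanoyl)oxy]phenyl (3S)-3-acetoxybutanoate
Product: 14 2,5-dihydroxy-3,6-bis(4-hydroxyphenyl)-4-[(3-phenylpropanoyl)oxy]phenyl (3S)-3-acetoxybutanoate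
Conditions: H2 (1 atm), 10% Pd/C, EtOAc, rt
Reagents that add atoms: none
Why: Catalytic hydrogenolysis of the four benzyl aryl ethers over Pd/C under neutral conditions, which leaves both aryl esters, the acetate and the stereocentre alone and, being free of acid and base, does not move an acyl group onto a neighbouring new hydroxyl.

**Compound list**
1 | tetrabromo-1,4-benzoquinone (bromanil) | O=C1C(Br)=C(Br)C(=O)C(Br)=C1Br | starting material
2 | 2-(benzyloxy)-3,5,6-tribromo-1,4-benzoquinone | O=C1C(OCc2ccccc2)=C(Br)C(=O)C(Br)=C1Br | intermediate (not isolated)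
3 | 2,5-bis(benzyloxy)-3,6-dibromo-1,4-benzoquinone | O=C1C(OCc2ccccc2)=C(Br)C(=O)C(OCc2ccccc2)=C1Br | intermediate
4 | [4-(benzyloxy)phenyl]boronic acid | OB(O)c1ccc(OCc2ccccc2)cc1 | starting material
5 | 2,5-bis(benzyloxy)-3-[4-(benzyloxy)phenyl]-6-bromo-1,4-benzoquinone | O=C1C(OCc2ccccc2)=C(c2ccc(OCc3ccccc3)cc2)C(=O)C(OCc2ccccc2)=C1Br | intermediate (not isolated)
6 | 2,5-bis(benzyloxy)-3,6-bis[4-(benzyloxy)phenyl]-1,4-benzoquinone | O=C1C(OCc2ccccc2)=C(c2ccc(OCc3ccccc3)cc2)C(=O)C(OCc2ccccc2)=C1c1ccc(OCc2ccccc2)cc1 | intermediate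
7 | 2,5-bis(benzyloxy)-3,6-bis[4-(benzyloxy)phenyl]benzene-1,4-diol | Oc1c(OCc2ccccc2)c(-c2ccc(OCc3ccccc3)cc2)c(O)c(OCc2ccccc2)c1-c1ccc(OCc2ccccc2)cc1 | intermediate
8 | 3-phenylpropanoyl chloride | O=C(Cl)CCc1ccccc1 | starting material
9 | 2,5-bis(benzyloxy)-3,6-bis[4-(benzyloxy)phenyl]-4-hydroxyphenyl 3-phenylpropanoate | O=C(CCc1ccccc1)Oc1c(OCc2ccccc2)c(-c2ccc(OCc3ccccc3)cc2)c(O)c(OCc2ccccc2)c1-c1ccc(OCc2ccccc2)cc1 | intermediate
10 | (S)-3-hydroxybutanoic acid | C[C@H](O)CC(=O)O | starting material
11 | (S)-3-acetoxybutanoic acid | CC(=O)O[C@@H](C)CC(=O)O | intermediate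
12 | O-[(3S)-3-acetoxybutanoyl]-N,N'-dicyclohexylisourea | CC(=O)O[C@@H](C)CC(=O)OC(=NC1CCCCC1)NC1CCCCC1 | intermediate (not isolated)
13 | 2,5-bis(benzyloxy)-3,6-bis[4-(benzyloxy)phenyl]-4-[(3-phenylpropanoyl)oxy]phenyl (3S)-3-acetoxybutanoate | CC(=O)O[C@@H](C)CC(=O)Oc1c(OCc2ccccc2)c(-c2ccc(OCc3ccccc3)cc2)c(OC(=O)CCc2ccccc2)c(OCc2ccccc2)c1-c1ccc(OCc2ccccc2)cc1 | intermediate
14 | 2,5-dihydroxy-3,6-bis(4-hydroxyphenyl)-4-[(3-phenylpropanoyl)oxy]phenyl (3S)-3-acetoxybutanoate | CC(=O)O[C@@H](C)CC(=O)Oc1c(O)c(-c2ccc(O)cc2)c(OC(=O)CCc2ccccc2)c(O)c1-c1ccc(O)cc1 | target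

**Totals**
Total step count: 7. Longest linear sequence: 6 steps (steps 1, 2, 3, 4, 6, 7, from bromanil); step 5 is a one-step side branch.

**Three steps most likely to fail**

Step 2 (double Suzuki–Miyaura on the quinone). The quinone can oxidise the phosphine and the active palladium, wet carbonate at 90 °C can hydrolyse the vinylogous benzyl esters, and the second coupling may stall at 5. The fallback sets out from 3 and comes back at 7, so it also replaces step 3; it does the coupling on an arene instead of a quinone. Compound 3 is reduced with Na2S2O4 in THF/H2O to 2,5-bis(benzyloxy)-3,6-dibromobenzene-1,4-diol F1. Its two hydroxyl groups are capped with chloromethyl methyl ether and iPr2NEt in CH2Cl2 to give 1,4-bis(benzyloxy)-2,5-dibromo-3,6-bis(methoxymethoxy)benzene F2. This is coupled with 4 using Pd(OAc)2/SPhos and K3PO4 in toluene/H2O at 100 °C to give 1,4-bis(benzyloxy)-2,5-bis[4-(benzyloxy)phenyl]-3,6-bis(methoxymethoxy)benzene F3. Both acetals are then removed with HCl in MeOH/THF at 40 °C, which leaves the benzyl ethers and gives 7.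

Step 4 (mono-acylation of a symmetric diol). The product distribution is close to statistical, and 7 re-oxidises to 6 in air under basic conditions. The fallback sets out from 7 and comes back at 9; it replaces selective acylation by selective de-acylation. Compound 7 is acylated on both oxygens with excess 8 (pyridine, DMAP, CH2Cl2, rt) to the air-stable 2,5-bis(benzyloxy)-3,6-bis[4-(benzyloxy)phenyl]-1,4-phenylene bis(3-phenylpropanoate) F4. One ester is then cleaved with pyrrolidine (1.0 equiv) in THF at 0 °C. The phenol(ate) set free is para to the remaining ester and makes it a much poorer leaving group, so aminolysis stops at 9. Diester formed as by-product in step 4 can be fed into the same operation.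

Step 6 (esterification of the hindered phenol). The hydroxyl of 9 is flanked by a benzyloxy and an aryl group; the activated beta-acetoxy acid can lose acetic acid to a crotonate or rearrange to the N-acylurea. The fallback sets out from 9 and comes back at 13; it builds the side chain on the phenol and sets the stereocentre by catalyst control instead of buying it. Compound 9 is heated with 2,2,6-trimethyl-4H-1,3-dioxin-4-one in toluene at 110 °C; the small, very reactive acetylketene gives 2,5-bis(benzyloxy)-3,6-bis[4-(benzyloxy)phenyl]-4-[(3-phenylpropanoyl)oxy]phenyl 3-oxobutanoate F5. Noyori asymmetric hydrogenation of the ketone with RuCl2[(S)-BINAP] and H2 (50 atm) in CH2Cl2/EtOH at 40 °C, which does not cleave benzyl ethers, gives 2,5-bis(benzyloxy)-3,6-bis[4-(benzyloxy)phenyl]-4-[(3-phenylpropanoyl)oxy]phenyl (3S)-3-hydroxybutanoate F6. Acetylation of the only free hydroxyl with acetic anhydride and pyridine at 0 °C gives 13.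

**Further compounds**
F1 | step 2 | 2,5-bis(benzyloxy)-3,6-dibromobenzene-1,4-diol | Oc1c(OCc2ccccc2)c(Br)c(O)c(OCc2ccccc2)c1Br
F2 | step 2 | 1,4-bis(benzyloxy)-2,5-dibromo-3,6-bis(methoxymethoxy)benzene | COCOc1c(OCc2ccccc2)c(Br)c(OCOC)c(OCc2ccccc2)c1Br
F3 | step 2 | 1,4-bis(benzyloxy)-2,5-bis[4-(benzyloxy)phenyl]-3,6-bis(methoxymethoxy)benzene | COCOc1c(OCc2ccccc2)c(-c2ccc(OCc3ccccc3)cc2)c(OCOC)c(OCc2ccccc2)c1-c1ccc(OCc2ccccc2)cc1
F4 | step 4 | 2,5-bis(benzyloxy)-3,6-bis[4-(benzyloxy)phenyl]-1,4-phenylene bis(3-phenylpropanoate) | O=C(CCc1ccccc1)Oc1c(OCc2ccccc2)c(-c2ccc(OCc3ccccc3)cc2)c(OC(=O)CCc2ccccc2)c(OCc2ccccc2)c1-c1ccc(OCc2ccccc2)cc1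
F5 | step 6 | 2,5-bis(benzyloxy)-3,6-bis[4-(benzyloxy)phenyl]-4-[(3-phenylpropanoyl)oxy]phenyl 3-oxobutanoate | CC(=O)CC(=O)Oc1c(OCc2ccccc2)c(-c2ccc(OCc3ccccc3)cc2)c(OC(=O)CCc2ccccc2)c(OCc2ccccc2)c1-c1ccc(OCc2ccccc2)cc1
F6 | step 6 | 2,5-bis(benzyloxy)-3,6-bis[4-(benzyloxy)phenyl]-4-[(3-phenylpropanoyl)oxy]phenyl (3S)-3-hydroxybutanoate | C[C@H](O)CC(=O)Oc1c(OCc2ccccc2)c(-c2ccc(OCc3ccccc3)cc2)c(OC(=O)CCc2ccccc2)c(OCc2ccccc2)c1-c1ccc(OCc2ccccc2)cc1
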